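## Structural features

The target is a 2,3-dihydrobenzofuran: a benzene ring fused through C3a and C7a to a five-membered ring that holds O1, C2 and C3. C2 carries a 1-formylvinyl (2-substituted acrolein) unit, C3 carries an (E)-2-methylbut-2-enoate (tiglate), and C5, para to O1, carries a 1-(tigloyloxy)ethyl chain. C2 (R) and C3 (S) are adjacent and trans. The third centre, C1' (R) of the side chain, lies across the arene and cannot be relayed from the ring, so a reagent has to set it. Both esters sit on oxygen-activated benzylic carbons (C3 ortho and C1' para to the ring oxygen), so acid can ionise them, and loss of tiglic acid across C2–C3 would aromatise the heterocycle to a benzofuran. The enal is a polymerisable Michael acceptor and the tiglates must keep their E geometry. The real difficulty is to set the trans C2/C3 pair in one absolute sense independently of C1', and then to finish under conditions mild enough for these sensitive sites. The key step uses the fact that C2 is a single carbon bonded only to O1, C3 and the acrolein carbon. It can therefore come in as the nucleophilic carbon of an allyl sulfonium ylide that bonds first to the aldehyde carbon (future C3) and then to the phenol oxygen (O1) of a salicylaldehyde, which already holds O1, C7a, C3a, C3 and the whole arene.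

## Logic of the disconnections

22 to 21: no skeletal bond is cut; the aldehyde is taken back to a primary allylic alcohol. The enal is the most reactive group of 22 and is best made last. The demand is an oxidant that touches only an allylic alcohol and leaves two benzylic esters alone.

21 to 19 by way of 20: the O–Si bond of the primary alcohol and the two acyl C–O bonds are cut. Both tiglates go on together once both secondary hydroxyls are free and the primary one is masked. This removes both esters and their E-alkenes from all earlier steps. The demand is acylation without elimination or deconjugation, and later desilylation that does not ionise the benzylic esters.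

19 to 18: only the Si–O bond at C1' is cut. The side-chain carbinol has to be masked while the arene is a phenoxide, because a better leaving group there would invite quinone methide formation. The forward step must distinguish a secondary triethylsilyl ether from a primary tert-butyldiphenylsilyl ether under conditions that are not acidic, since C1' is a para-oxygen-activated benzylic carbon. A triethylsilyl group is chosen at C1' for that reason, in preference to a bulkier silyl group that would need acid.

18 to 7 and 14: the C2–C3 and O1–C2 bonds are cut. This is the strategic cut. It removes the heterocycle and both ring stereocentres at once and leaves an achiral-at-the-ring salicylaldehyde and a one-carbon ylide donor that already carries the masked acrolein. The forward step has to add the ylide carbon to the aldehyde with face control, close trans, and react at the alpha carbon of the allyl unit.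

7 to 1 by way of 5, 4, 3 and 2: the aryl–CHO bond is cut first (through 6), which is possible because the hydroxyl directs to the only free ortho position and the para position is occupied. Then the silyl groups are removed on paper and the carbinol C–H bond is traced to the ketone of 1. The demand is an enantioselective ketone reduction; the phenol is silylated beforehand so that the ketone behaves like an ordinary 4-alkoxyacetophenone.

14 to 13 and 10: the S–CH2 bond is cut, giving an allylic bromide and a C2-symmetric sulfide. Because the sulfide is C2-symmetric, alkylation can give only one sulfonium isomer.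

13 to 11 by way of 12, and 10 to 8 by way of 9: the C–Br and O–Si bonds lead back to a symmetrical diol, which needs one monoprotection. The two C–S bonds of 10 lead back to a chiral diol, which needs a double displacement with clean inversion.

## Other disconnections considered

Alternative 1: The cut is the O1–C2 bond, traced back to a six-membered ring. The isopropenyl dihydrobenzofuran A1 would arise by ring contraction of the 3-hydroxychroman A2. A2 would come from chromene A3 by manganese–salen ((salen)MnCl) epoxidation and opening of the epoxide at C4 by tiglate.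
- Forward key step: Tf2O and 2,6-di-tert-butyl-4-methylpyridine would activate the C3 hydroxyl of A2. The ring oxygen antiperiplanar to it would shift from C2 to C3 with inversion, and the tertiary cation left behind would lose a methyl proton.
- In favour: the stereo-defining epoxidation of a 2,2-dimethylchromene is catalytic and very reliable, which is better than a stoichiometric chiral sulfide. Both tiglates are carried through with no protecting group, which is also better.
- Against: the trans C4 tiglate of A2 is as well placed as the ring oxygen to take part (acyloxonium formation). The cation could also lose the ring proton, and a benzylic ester could ionise under Tf2O. A1 still lacks the aldehyde, so an allylic oxidation with SeO2 would have to pick the isopropenyl methyl out of four tiglate methyl groups on an acid-sensitive substrate.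
- Comparison: the step count is probably equal or lower. The key step and the last step are each less secure than anything in the chosen plan, which carries the acrolein carbon at a protected alcohol level from the start.

Alternative 2: The cut is the aryl ether bond C7a–O1. The acetyl dihydrobenzofuran A4 would come from the open-chain fluoroarene A5.
- Forward key step: Cs2CO3 in DMF would generate the C2 alkoxide of A5, which adds to the fluorine-bearing carbon; the para acetyl group stabilises the adduct and fluoride leaves.
- In favour: the ring closure neither creates nor touches a stereocentre and needs no epoxide opening. On mechanistic security of the cyclisation itself it is the better of the two. The acetyl group both activates the arene and is the latent C1' carbinol.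
- Against: A5 needs both carbinol centres set beforehand in the anti sense and enantioselectively, with the silyl group on the benzylic oxygen only. Base-promoted 1,2-silyl migration would move the alkoxide to the benzylic oxygen, from which no ring can close. One para acetyl is a modest activator, so heating would expose the enolisable ketone. C1' would then be set late by a reagent-controlled reduction, followed by the same protecting-group end-game.
- Comparison: two stereocentres made in separate operations plus a late reduction make it longer than the chosen plan, which makes both ring centres and the ring in one flask.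

Alternative 3: The cut removes three arene bonds (C3a–C7a, C4–C5, C6–C7). The silylated dihydrobenzofuran A6 would be assembled from diyne A7 and monoyne A8.
- Forward key step: RhCl(PPh3)3 would couple the silyl ynol ether and the terminal alkyne of A7 to a rhodacycle that inserts A8, closing the benzene and dihydrofuran rings together.
- In favour: all three stereocentres are made beforehand and are not touched. C1' comes from a commercially available enantiopure propargylic alcohol, so no asymmetric reduction is needed, which is better on that point. The conditions are neutral.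
- Against: the ynol ether is long to make and hydrolytically fragile. The position of the side chain (C5 against C6) rests only on steric steering by the trimethylsilyl group. The 1,1-disubstituted alkene of A7 is a competing partner for the rhodacycle. The trimethylsilyl group must later be removed with acid that threatens the benzylic C–O bonds. Two secondary silyl ethers and one primary one then need the same differentiation as in the chosen plan.
- Comparison: it is the longest of the four, and it builds an arene that the chosen plan buys.

Key step: step 11

Assumption: the ylide from the (2R,5R)-thiolanium salt is taken to attack the aldehyde with the same facial sense as the corresponding benzyl ylide does with aromatic aldehydes, which leads to the (S,S)-epoxide; if the sense proved opposite, the enantiomeric salt would be used with no other change.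

## Route

Step 1
Reactants: 1 4'-hydroxyacetophenone
Product: 2 4'-(tert-butyldimethylsilyloxy)acetophenone
Conditions: TBSCl, imidazole, DMF, rt
Reagents that add atoms: tert-butyldimethylsilyl chloride, CC(C)(C)[Si](C)(C)Cl
Why: Standard silylation of a phenol; masking the acidic, strongly donating hydroxyl makes the ketone behave like a 4-alkoxyacetophenone in the reduction that follows.

Step 2
Reactants: 2 4'-(tert-butyldimethylsilyloxy)acetophenone
Product: 3 (1R)-1-[4-(tert-butyldimethylsilyloxy)phenyl]ethanol
Conditions: RuCl(p-cymene)[(R,R)-TsDPEN] (1 mol %), HCO2H/Et3N (5:2), 30 °C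
Reagents that add atoms: none
Why: Noyori asymmetric transfer hydrogenation; the (R,R)-diamine catalyst should deliver hydride to the Si face of the aryl methyl ketone through its six-membered transition state and set the (R) carbinol centre, as it does for other 4-oxygenated acetophenones, and the aryl silyl ether tolerates the weakly acidic medium.

Step 3
Reactants: 3 (1R)-1-[4-(tert-butyldimethylsilyloxy)phenyl]ethanol
Product: 4 tert-butyldimethyl{4-[(1R)-1-(triethylsilyloxy)ethyl]phenoxy}silane
Conditions: TESCl, imidazole, CH2Cl2, 0 °C
Reagents that add atoms: chlorotriethylsilane, CC[Si](CC)(CC)Cl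
Why: Standard silylation of a secondary benzylic alcohol at oxygen, so C1' is retained; the triethylsilyl group is chosen because it can later be removed beside a primary tert-butyldiphenylsilyl ether under nearly neutral fluoride conditions.

Step 4
Reactants: 4 tert-butyldimethyl{4-[(1R)-1-(triethylsilyloxy)ethyl]phenoxy}silane
Product: 5 4-[(1R)-1-(triethylsilyloxy)ethyl]phenol
Conditions: K2CO3 (0.3 equiv), MeOH, 0 °C → rt
Reagents that add atoms: none
Why: Chemoselective desilylation; aryl silyl ethers are cleaved by mild base far faster than alkyl silyl ethers because phenoxide is the better leaving group, so the phenol should be freed while the secondary triethylsilyl ether stays.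

Step 5
Reactants: 5 4-[(1R)-1-(triethylsilyloxy)ethyl]phenol
Product: 7 2-hydroxy-5-[(1R)-1-(triethylsilyloxy)ethyl]benzaldehyde, via hydroxymethylphenol 6 (not isolated)
Conditions: MgCl2, Et3N, (CH2O)n, THF, reflux; aq NH4Cl work-up
Reagents that add atoms: paraformaldehyde (formaldehyde), C=O
Why: Magnesium-mediated ortho-formylation of a phenol (Casnati–Skattebøl type): the magnesium phenoxide directs formaldehyde to the free ortho position to give 6, which a second formaldehyde oxidises by hydride transfer; the para position is blocked, the chelated product resists a second formylation, and the mildly basic medium and buffered work-up should spare the silyl ether.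

Step 6
Reactants: 8 (2S,5S)-hexane-2,5-diol
Product: 9 (2S,5S)-hexane-2,5-diyl dimethanesulfonate
Conditions: MsCl, Et3N, CH2Cl2, 0 °C
Reagents that add atoms: methanesulfonyl chloride, CS(=O)(=O)Cl
Why: Mesylation takes place at oxygen, so both (S) centres are retained and both hydroxyls become leaving groups.

Step 7
Reactants: 9 (2S,5S)-hexane-2,5-diyl dimethanesulfonate
Product: 10 (2R,5R)-2,5-dimethylthiolane
Conditions: Na2S·9H2O, DMSO, rt
Reagents that add atoms: sodium sulfide, [Na+].[Na+].[S-2]
Why: Double SN2 displacement by sulfide with inversion at both carbons turns the (2S,5S) dimesylate into the C2-symmetric (2R,5R) thiolane; the second displacement is a fast 5-exo-tet ring closure that outruns elimination.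

Step 8
Reactants: 11 2-methylenepropane-1,3-diol
Product: 12 2-[(tert-butyldiphenylsilyloxy)methyl]prop-2-en-1-ol
Conditions: NaH (1.0 equiv), THF, 0 °C; TBDPSCl, 0 °C → rt
Reagents that add atoms: tert-butyldiphenylsilyl chloride, CC(C)(C)[Si](Cl)(c1ccccc1)c1ccccc1
Why: Monoprotection of a symmetrical diol; one equivalent of NaH followed by the silyl chloride should silylate one of the two equivalent primary hydroxyls.

Step 9
Reactants: 12 2-[(tert-butyldiphenylsilyloxy)methyl]prop-2-en-1-ol
Product: 13 {[2-(bromomethyl)prop-2-en-1-yl]oxy}(tert-butyl)diphenylsilane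
Conditions: CBr4, PPh3, CH2Cl2, 0 °C
Reagents that add atoms: carbon tetrabromide, BrC(Br)(Br)Br
Why: Appel bromination; displacement at a primary allylic carbon under neutral conditions that spare the silyl ether.

Step 10
Reactants: 13 {[2-(bromomethyl)prop-2-en-1-yl]oxy}(tert-butyl)diphenylsilane; 10 (2R,5R)-2,5-dimethylthiolane
Product: 14 (2R,5R)-1-{2-[(tert-butyldiphenylsilyloxy)methyl]prop-2-en-1-yl}-2,5-dimethylthiolanium tetrafluoroborate
Conditions: AgBF4, CH2Cl2, 0 °C → rt, dark
Reagents that add atoms: silver tetrafluoroborate, [Ag+].F[B-](F)(F)F
Why: S-alkylation of the sulfide by the allylic bromide, driven by precipitation of AgBr and giving the non-nucleophilic tetrafluoroborate; the two lone pairs of the C2-symmetric sulfide are equivalent, so a single sulfonium salt should form.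

Step 11
Reactants: 7 2-hydroxy-5-[(1R)-1-(triethylsilyloxy)ethyl]benzaldehyde; 14 (2R,5R)-1-{2-[(tert-butyldiphenylsilyloxy)methyl]prop-2-en-1-yl}-2,5-dimethylthiolanium tetrafluoroborate
Product: 18 (2R,3S)-2-[3-(tert-butyldiphenylsilyloxy)prop-1-en-2-yl]-5-[(1R)-1-(triethylsilyloxy)ethyl]-2,3-dihydrobenzofuran-3-ol, via sulfonium ylide 15 (not isolated), via anti betaine 16 (not isolated), via trans vinyl epoxide 17 (not isolated)
Conditions: KOH (2.5 equiv), MeCN/H2O (9:1), 0 °C → rt
Reagents that add atoms: none
Why: KOH converts 7 into its phenoxide and deprotonates the allylic S–CH2 of 14 to ylide 15, whose alpha carbon adds to the aldehyde to give anti betaine 16; the alkoxide of 16 expels the thiolane by 3-exo-tet closure to trans vinyl epoxide 17, and the ortho phenoxide then attacks the allylic epoxide carbon with inversion to give 18. The closest known reactions are the Corey–Chaykovsky annulation of salicylaldehydes with sulfur ylides to trans-2-substituted 2,3-dihydrobenzofuran-3-ols and the epoxidation of aromatic aldehydes by 2-substituted allyl ylides of C2-symmetric thiolanes. The dihydrofuran ring closes by a 5-endo opening of the epoxide, the only mode open to an oxygen held on the neighbouring arene carbon (a 4-exo closure is out of reach), and the allylic activation of the breaking C–O bond helps it. C3 (S) is fixed in the C–C bond-forming event: the C2-symmetric thiolane shields one face of the ylide, so one face of the aldehyde is attacked. C2 (R) follows from the anti mode of addition, which a 2-substituted allylide prefers under reversible protic conditions, and from two successive inversions at that carbon (sulfide displaced by alkoxide, then epoxide oxygen displaced by phenoxide), which together give the trans 2,3 relationship. The step needs alpha and not gamma attack of the allylide, which is the productive path because only the alpha adduct can close to an epoxide, and deprotonation at the allylic CH2 and not at the ring CH–S carbons, which the higher acidity of the allylic position secures. The 2-silyloxymethyl group makes a 1,3-shift of sulfur degenerate, and the remote C1' centre is too far away to bias the outcome, so the reagent alone decides.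

Step 12
Reactants: 18 (2R,3S)-2-[3-(tert-butyldiphenylsilyloxy)prop-1-en-2-yl]-5-[(1R)-1-(triethylsilyloxy)ethyl]-2,3-dihydrobenzofuran-3-ol
Product: 19 (2R,3S)-2-[3-(tert-butyldiphenylsilyloxy)prop-1-en-2-yl]-5-[(1R)-1-hydroxyethyl]-2,3-dihydrobenzofuran-3-ol
Conditions: HF·pyridine, pyridine, THF, 0 °C
Reagents that add atoms: none
Why: Fluoride-mediated desilylation under pyridine buffering; a secondary triethylsilyl ether is cleaved orders of magnitude faster than a primary tert-butyldiphenylsilyl ether, and the nearly neutral medium avoids ionising the para-oxygen-activated benzylic C–O bond, so C1' keeps its configuration.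

Step 13
Reactants: 19 (2R,3S)-2-[3-(tert-butyldiphenylsilyloxy)prop-1-en-2-yl]-5-[(1R)-1-hydroxyethyl]-2,3-dihydrobenzofuran-3-ol
Product: 20 (2R,3S)-2-[3-(tert-butyldiphenylsilyloxy)prop-1-en-2-yl]-5-[(1R)-1-(tigloyloxy)ethyl]-2,3-dihydrobenzofuran-3-yl tiglate
Conditions: tigloyl chloride (3 equiv), pyridine, DMAP (cat.), CH2Cl2, 0 °C → rt
Reagents that add atoms: tigloyl chloride ((E)-2-methylbut-2-enoyl chloride), C/C=C(\C)C(=O)Cl
Why: DMAP-catalysed acylation of both secondary benzylic alcohols at oxygen, so C3 and C1' are retained; pyridine in place of a trialkylamine limits ketene formation and deconjugation of the tigloyl unit, and in the trans isomer H2 is syn to the C3 ester, so base-induced anti elimination to the benzofuran is disfavoured.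

Step 14
Reactants: 20 (2R,3S)-2-[3-(tert-butyldiphenylsilyloxy)prop-1-en-2-yl]-5-[(1R)-1-(tigloyloxy)ethyl]-2,3-dihydrobenzofuran-3-yl tiglate
Product: 21 (2R,3S)-2-(3-hydroxyprop-1-en-2-yl)-5-[(1R)-1-(tigloyloxy)ethyl]-2,3-dihydrobenzofuran-3-yl tiglate
Conditions: HF·pyridine, pyridine, THF, 0 °C → rt
Reagents that add atoms: none
Why: Buffered HF·pyridine removes the primary silyl ether; the esters are inert to fluoride under these conditions, and acyl migration from O3 to the new hydroxyl would need an unfavourable seven-membered transition state.

Step 15
Reactants: 21 (2R,3S)-2-(3-hydroxyprop-1-en-2-yl)-5-[(1R)-1-(tigloyloxy)ethyl]-2,3-dihydrobenzofuran-3-yl tiglate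
Product: 22 (2R,3S)-2-(3-oxoprop-1-en-2-yl)-5-[(1R)-1-(tigloyloxy)ethyl]-2,3-dihydrobenzofuran-3-yl tiglate (target)
Conditions: MnO2 (excess), CH2Cl2, rt
Reagents that add atoms: none
Why: MnO2 oxidises allylic alcohols selectively under neutral heterogeneous conditions; no free benzylic hydroxyl remains, and the esters and the acid-sensitive benzylic C–O bonds should not be affected.

## Compound list

1 | 4'-hydroxyacetophenone | CC(=O)c1ccc(O)cc1 | starting material
2 | 4'-(tert-butyldimethylsilyloxy)acetophenone | CC(=O)c1ccc(O[Si](C)(C)C(C)(C)C)cc1 | intermediate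
3 | (1R)-1-[4-(tert-butyldimethylsilyloxy)phenyl]ethanol | C[C@@H](O)c1ccc(O[Si](C)(C)C(C)(C)C)cc1 | intermediate
4 | tert-butyldimethyl{4-[(1R)-1-(triethylsilyloxy)ethyl]phenoxy}silane | C[C@@H](O[Si](CC)(CC)CC)c1ccc(O[Si](C)(C)C(C)(C)C)cc1 | intermediate
5 | 4-[(1R)-1-(triethylsilyloxy)ethyl]phenol | C[C@@H](O[Si](CC)(CC)CC)c1ccc(O)cc1 | intermediate
6 | 2-(hydroxymethyl)-4-[(1R)-1-(triethylsilyloxy)ethyl]phenol (present as its magnesium phenoxide) | C[C@@H](O[Si](CC)(CC)CC)c1ccc(O)c(CO)c1 | intermediate
7 | 2-hydroxy-5-[(1R)-1-(triethylsilyloxy)ethyl]benzaldehyde | O=Cc1cc([C@@H](C)O[Si](CC)(CC)CC)ccc1O | intermediate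
8 | (2S,5S)-hexane-2,5-diol | C[C@H](O)CC[C@H](C)O | starting material
9 | (2S,5S)-hexane-2,5-diyl dimethanesulfonate | C[C@H](OS(C)(=O)=O)CC[C@H](C)OS(C)(=O)=O | intermediate
10 | (2R,5R)-2,5-dimethylthiolane | C[C@@H]1CC[C@@H](C)S1 | intermediate
11 | 2-methylenepropane-1,3-diol | C=C(CO)CO | starting material
12 | 2-[(tert-butyldiphenylsilyloxy)methyl]prop-2-en-1-ol | C=C(CO)CO[Si](c1ccccc1)(c1ccccc1)C(C)(C)C | intermediate
13 | {[2-(bromomethyl)prop-2-en-1-yl]oxy}(tert-butyl)diphenylsilane | C=C(CBr)CO[Si](c1ccccc1)(c1ccccc1)C(C)(C)C | intermediate
14 | (2R,5R)-1-{2-[(tert-butyldiphenylsilyloxy)methyl]prop-2-en-1-yl}-2,5-dimethylthiolanium tetrafluoroborate | C=C(CO[Si](c1ccccc1)(c1ccccc1)C(C)(C)C)C[S+]1[C@H](C)CC[C@H]1C.F[B-](F)(F)F | intermediate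
15 | sulfonium ylide of 14 (allylide, carbanion on the former S–CH2 carbon) | C=C(CO[Si](c1ccccc1)(c1ccccc1)C(C)(C)C)[CH-][S+]1[C@H](C)CC[C@H]1C | intermediate
16 | anti betaine: (1S,2R)-3-[(tert-butyldiphenylsilyloxy)methyl]-2-[(2R,5R)-2,5-dimethylthiolanium-1-yl]-1-{2-hydroxy-5-[(1R)-1-(triethylsilyloxy)ethyl]phenyl}but-3-en-1-olate (present as its phenoxide) | Oc1ccc([C@@H](C)O[Si](CC)(CC)CC)cc1[C@H]([O-])[C@@H](C(=C)CO[Si](c1ccccc1)(c1ccccc1)C(C)(C)C)[S+]1[C@H](C)CC[C@H]1C | intermediate
17 | 2-{(2S,3S)-3-[3-(tert-butyldiphenylsilyloxy)prop-1-en-2-yl]oxiran-2-yl}-4-[(1R)-1-(triethylsilyloxy)ethyl]phenol (trans vinyl epoxide, present as its phenoxide) | Oc1ccc([C@@H](C)O[Si](CC)(CC)CC)cc1[C@@H]1O[C@H]1C(=C)CO[Si](c1ccccc1)(c1ccccc1)C(C)(C)C | intermediate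
18 | (2R,3S)-2-[3-(tert-butyldiphenylsilyloxy)prop-1-en-2-yl]-5-[(1R)-1-(triethylsilyloxy)ethyl]-2,3-dihydrobenzofuran-3-ol | C=C(CO[Si](c1ccccc1)(c1ccccc1)C(C)(C)C)[C@H]1Oc2ccc([C@@H](C)O[Si](CC)(CC)CC)cc2[C@@H]1O | intermediate
19 | (2R,3S)-2-[3-(tert-butyldiphenylsilyloxy)prop-1-en-2-yl]-5-[(1R)-1-hydroxyethyl]-2,3-dihydrobenzofuran-3-ol | C=C(CO[Si](c1ccccc1)(c1ccccc1)C(C)(C)C)[C@H]1Oc2ccc([C@@H](C)O)cc2[C@@H]1O | intermediate
20 | (2R,3S)-2-[3-(tert-butyldiphenylsilyloxy)prop-1-en-2-yl]-5-[(1R)-1-(tigloyloxy)ethyl]-2,3-dihydrobenzofuran-3-yl tiglate | C=C(CO[Si](c1ccccc1)(c1ccccc1)C(C)(C)C)[C@H]1Oc2ccc([C@@H](C)OC(=O)/C(C)=C/C)cc2[C@@H]1OC(=O)/C(C)=C/C | intermediate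
21 | (2R,3S)-2-(3-hydroxyprop-1-en-2-yl)-5-[(1R)-1-(tigloyloxy)ethyl]-2,3-dihydrobenzofuran-3-yl tiglate | C=C(CO)[C@H]1Oc2ccc([C@@H](C)OC(=O)/C(C)=C/C)cc2[C@@H]1OC(=O)/C(C)=C/C | intermediate
22 | (2R,3S)-2-(3-oxoprop-1-en-2-yl)-5-[(1R)-1-(tigloyloxy)ethyl]-2,3-dihydrobenzofuran-3-yl tiglate | C=C(C=O)[C@H]1Oc2ccc([C@@H](C)OC(=O)/C(C)=C/C)cc2[C@@H]1OC(=O)/C(C)=C/C | target

## Step count and least certain steps

Total: 15 steps. Longest linear sequence: 10 steps (steps 1 to 5, then 11 to 15, from 1). The sulfonium arm (steps 6 to 10) is convergent.

Step 11 (key step). The most likely failure is erosion of trans and facial selectivity. The aldehyde of 7 is deactivated as its phenoxide, so addition is slow and the balance between reversible and irreversible betaine formation may shift. Direct displacement of the sulfide by the phenoxide within the betaine (one inversion where two are intended) would give the cis isomer, and a slow 5-endo opening could leave the epoxide unclosed. Fallback: separate the epoxidation from the ring closure. Starting from 7, the phenol would be silylated (TBSCl, imidazole) to 2-(tert-butyldimethylsilyloxy)-5-[(1R)-1-(triethylsilyloxy)ethyl]benzaldehyde F1, an ordinary aromatic aldehyde for the allyl ylide. The ylide from 14 (KHMDS, THF, −78 °C) would convert F1 into the aryl silyl ether of the trans vinyl epoxide, tert-butyl{2-[(2S,3S)-3-(3-(tert-butyldiphenylsilyloxy)prop-1-en-2-yl)oxiran-2-yl]-4-[(1R)-1-(triethylsilyloxy)ethyl]phenoxy}dimethylsilane F2. K2CO3 in MeOH would then release the phenoxide, and the route is rejoined at 17, which closes to 18 in the same flask.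

Step 5. The most likely failure is loss of the benzylic silyloxy group by a quinone-methide-type elimination from the magnesium phenoxide at reflux, or cleavage of the triethylsilyl ether by the Lewis acidic medium or at work-up, either of which would racemise or destroy C1'. Fallback: formylation by halogen–metal exchange at low temperature. Starting from 5, ortho-bromination (NBS, catalytic i-Pr2NH, CH2Cl2, 0 °C) would give 2-bromo-4-[(1R)-1-(triethylsilyloxy)ethyl]phenol F3. Treatment with n-BuLi (2.2 equiv, THF, −78 °C) and then DMF would give the aldehyde, and the route is rejoined at 7.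

Step 14. The most likely failure is slow cleavage of the robust primary silyl ether, with prolonged exposure to HF leading to ionisation of the oxygen-activated benzylic esters (loss of tiglic acid from C3 with aromatisation to the benzofuran, or racemisation at C1'). Fallback: put a much more labile silyl group on the primary oxygen before acylation. Starting from 18, TBAF would remove both silyl groups to give the triol (2R,3S)-2-(3-hydroxyprop-1-en-2-yl)-5-[(1R)-1-hydroxyethyl]-2,3-dihydrobenzofuran-3-ol F4. TESCl (1.05 equiv, 2,6-lutidine, CH2Cl2, −78 °C) would silylate the primary hydroxyl selectively to give (2R,3S)-5-[(1R)-1-hydroxyethyl]-2-[3-(triethylsilyloxy)prop-1-en-2-yl]-2,3-dihydrobenzofuran-3-ol F5. Double tigloylation as in step 13 would give (2R,3S)-5-[(1R)-1-(tigloyloxy)ethyl]-2-[3-(triethylsilyloxy)prop-1-en-2-yl]-2,3-dihydrobenzofuran-3-yl tiglate F6. A few minutes of buffered HF·pyridine at 0 °C would then free the primary alcohol, and the route is rejoined at 21. This detour also removes the rate-based selection of step 12, at the cost of one more step.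

Step 13. The most likely failure is incomplete acylation of the hindered C3 hydroxyl together with base-induced deconjugation or E/Z scrambling of the tigloyl unit through a ketene formed from the acid chloride. Fallback: a Yamaguchi esterification, which has no ketene pathway. Starting from 19, tiglic acid would be converted with 2,4,6-trichlorobenzoyl chloride and Et3N in toluene into the mixed anhydride (E)-2-methylbut-2-enoic 2,4,6-trichlorobenzoic anhydride F7, which with DMAP would acylate both hydroxyls. The route is rejoined at 20.

## Further compounds

F1 | step 11 | 2-(tert-butyldimethylsilyloxy)-5-[(1R)-1-(triethylsilyloxy)ethyl]benzaldehyde | O=Cc1cc([C@@H](C)O[Si](CC)(CC)CC)ccc1O[Si](C)(C)C(C)(C)C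
F2 | step 11 | tert-butyl{2-[(2S,3S)-3-(3-(tert-butyldiphenylsilyloxy)prop-1-en-2-yl)oxiran-2-yl]-4-[(1R)-1-(triethylsilyloxy)ethyl]phenoxy}dimethylsilane | CC(C)(C)[Si](C)(C)Oc1ccc([C@@H](C)O[Si](CC)(CC)CC)cc1[C@@H]1O[C@H]1C(=C)CO[Si](c1ccccc1)(c1ccccc1)C(C)(C)C
F3 | step 5 | 2-bromo-4-[(1R)-1-(triethylsilyloxy)ethyl]phenol | C[C@@H](O[Si](CC)(CC)CC)c1ccc(O)c(Br)c1
F4 | step 14 | (2R,3S)-2-(3-hydroxyprop-1-en-2-yl)-5-[(1R)-1-hydroxyethyl]-2,3-dihydrobenzofuran-3-ol | C=C(CO)[C@H]1Oc2ccc([C@@H](C)O)cc2[C@@H]1O
F5 | step 14 | (2R,3S)-5-[(1R)-1-hydroxyethyl]-2-[3-(triethylsilyloxy)prop-1-en-2-yl]-2,3-dihydrobenzofuran-3-ol | C=C(CO[Si](CC)(CC)CC)[C@H]1Oc2ccc([C@@H](C)O)cc2[C@@H]1O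
F6 | step 14 | (2R,3S)-5-[(1R)-1-(tigloyloxy)ethyl]-2-[3-(triethylsilyloxy)prop-1-en-2-yl]-2,3-dihydrobenzofuran-3-yl tiglate | C=C(CO[Si](CC)(CC)CC)[C@H]1Oc2ccc([C@@H](C)OC(=O)/C(C)=C/C)cc2[C@@H]1OC(=O)/C(C)=C/C
F7 | step 13 | (E)-2-methylbut-2-enoic 2,4,6-trichlorobenzoic anhydride | C/C=C(\C)C(=O)OC(=O)c1c(Cl)cc(Cl)cc1Cl
A1 | alternative 1 | (2R,3S)-2-(prop-1-en-2-yl)-5-[(1R)-1-(tigloyloxy)ethyl]-2,3-dihydrobenzofuran-3-yl tiglate | C=C(C)[C@H]1Oc2ccc([C@@H](C)OC(=O)/C(C)=C/C)cc2[C@@H]1OC(=O)/C(C)=C/C
A2 | alternative 1 | (3R,4S)-3-hydroxy-2,2-dimethyl-6-[(1R)-1-(tigloyloxy)ethyl]chroman-4-yl tiglate | CC1(C)Oc2ccc([C@@H](C)OC(=O)/C(C)=C/C)cc2[C@H](OC(=O)/C(C)=C/C)[C@H]1O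
A3 | alternative 1 | (1R)-1-(2,2-dimethyl-2H-chromen-6-yl)ethyl tiglate | CC1(C)C=Cc2cc([C@@H](C)OC(=O)/C(C)=C/C)ccc2O1
A4 | alternative 2 | (2R,3S)-5-acetyl-3-(tert-butyldimethylsilyloxy)-2-[3-(tert-butyldiphenylsilyloxy)prop-1-en-2-yl]-2,3-dihydrobenzofuran | C=C(CO[Si](c1ccccc1)(c1ccccc1)C(C)(C)C)[C@H]1Oc2ccc(C(C)=O)cc2[C@@H]1O[Si](C)(C)C(C)(C)C
A5 | alternative 2 | 1-{3-[(1S,2R)-1-(tert-butyldimethylsilyloxy)-3-[(tert-butyldiphenylsilyloxy)methyl]-2-hydroxybut-3-en-1-yl]-4-fluorophenyl}ethanone | C=C(CO[Si](c1ccccc1)(c1ccccc1)C(C)(C)C)[C@@H](O)[C@@H](O[Si](C)(C)C(C)(C)C)c1cc(C(C)=O)ccc1F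
A6 | alternative 3 | (2R,3S)-3-(tert-butyldimethylsilyloxy)-5-[(1R)-1-(tert-butyldimethylsilyloxy)ethyl]-2-[3-(tert-butyldiphenylsilyloxy)prop-1-en-2-yl]-7-(trimethylsilyl)-2,3-dihydrobenzofuran | C=C(CO[Si](c1ccccc1)(c1ccccc1)C(C)(C)C)[C@H]1Oc2c([Si](C)(C)C)cc([C@@H](C)O[Si](C)(C)C(C)(C)C)cc2[C@@H]1O[Si](C)(C)C(C)(C)C
A7 | alternative 3 | (3S,4R)-3-(tert-butyldimethylsilyloxy)-5-[(tert-butyldiphenylsilyloxy)methyl]-4-[(trimethylsilyl)ethynyloxy]hex-5-en-1-yne | C=C(CO[Si](c1ccccc1)(c1ccccc1)C(C)(C)C)[C@@H](OC#C[Si](C)(C)C)[C@@H](O[Si](C)(C)C(C)(C)C)C#C
A8 | alternative 3 | (R)-(but-3-yn-2-yloxy)(tert-butyl)dimethylsilane | C#C[C@@H](C)O[Si](C)(C)C(C)(C)C
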